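**Strategy.** The bicyclo[3.1.0]hex-2-ene core (cyclopentene C1–C5 fused to cyclopropane C1–C5–C6) is an isomer of an acyclic (2E,4Z,6E)-2,4,6-trimethyltrienoate, if the pyrone carbon on C6 is read as a masked carboxyl. A Lewis-acid-triggered conrotatory closure of the C4–C5 bond, followed by C1–C6 cyclopropane closure, should build both rings and all four contiguous stereocentres (C1, C4, C5, C6) in one operation. The precursor is a linear tetraenoate ester of (−)-8-phenylmenthol, whose bought stereocentres choose the π-face. The ester is then converted into the α-methoxy-γ-pyrone, and the pent-2-en-2-yl side chain is oxidised last by a singlet-oxygen ene reaction.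

Key step: step 8

Remark: "8-phenylmenthyl" means (1R,2S,5R)-5-methyl-2-(2-phenylpropan-2-yl)cyclohexyl; the facial sense in step 8 is the one predicted by the s-trans ester–aluminium complex model and is to be confirmed on crystalline ester 19 before the route goes on.

**Step 1**
Reactants: 1 prop-2-yn-1-ol
Product: 3 (2Z)-3-iodo-2-methylprop-2-en-1-ol, via alkenylmagnesium alkoxide 2 (not isolated)
Conditions: MeMgBr (3 equiv), CuI (10 mol%), Et2O, −10 °C to rt; then I2, −10 °C to rt
Reagents that add atoms: methylmagnesium bromide C[Mg]Br; iodine II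
Why: Copper-catalysed anti-carbomagnesiation of the propargylic alkoxide places magnesium cis to CH2O in a five-membered chelate, and iodinolysis with retention should give the (Z)-iodide.

**Step 2**
Reactants: 4 (−)-8-phenylmenthol; 5 2-bromopropanoyl bromide (racemic)
Product: 6 8-phenylmenthyl 2-bromopropanoate (both epimers at the bromide carbon)
Conditions: pyridine, DMAP (cat.), CH2Cl2, 0 °C to rt
Reagents that add atoms: none
Why: DMAP-catalysed acylation of the hindered secondary alcohol by the acyl bromide; the bromide-bearing centre is lost in step 3, so both epimers are used.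

**Step 3**
Reactants: 6 8-phenylmenthyl 2-bromopropanoate
Product: 8 8-phenylmenthyl 2-(triphenyl-λ5-phosphanylidene)propanoate, via phosphonium bromide 7 (not isolated)
Conditions: PPh3, toluene, 90 °C; then 2 M NaOH, CH2Cl2/H2O, rt
Reagents that add atoms: triphenylphosphine c1ccc(cc1)P(c1ccccc1)c1ccccc1
Why: SN2 quaternisation of PPh3 by the α-bromo ester and deprotonation of the salt should give the stabilised ylide.

**Step 4**
Reactants: 3 (2Z)-3-iodo-2-methylprop-2-en-1-ol; 8 8-phenylmenthyl 2-(triphenyl-λ5-phosphanylidene)propanoate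
Product: 10 8-phenylmenthyl (2E,4Z)-5-iodo-2,4-dimethylpenta-2,4-dienoate, via (2Z)-3-iodo-2-methylprop-2-enal 9 (not isolated)
Conditions: MnO2 (excess), CH2Cl2, rt, dark; filter; then 8, CH2Cl2, rt
Reagents that add atoms: none
Why: Allylic oxidation followed by Wittig olefination with a stabilised α-methyl ylide should give the (2E)-enoate while the (Z)-iodoalkene is carried through unchanged.

**Step 5**
Reactants: 11 (2E)-2-methylpent-2-enal
Product: 12 (3E)-1,1-dibromo-3-methylhexa-1,3-diene
Conditions: CBr4, PPh3, CH2Cl2, 0 °C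
Reagents that add atoms: carbon tetrabromide BrC(Br)(Br)Br
Why: Dibromo-olefination of the enal (first stage of the Corey–Fuchs sequence); the existing (E)-alkene is not touched.

**Step 6**
Reactants: 12 (3E)-1,1-dibromo-3-methylhexa-1,3-diene
Product: 14 (4E)-4-methylhept-4-en-2-yne, via lithium acetylide 13 (not isolated)
Conditions: n-BuLi (2.1 equiv), THF, −78 °C; then MeI, −78 °C to rt
Reagents that add atoms: iodomethane CI
Why: Bromine–lithium exchange, Fritsch–Buttenberg–Wiechell rearrangement and deprotonation give the acetylide (second stage of the Corey–Fuchs sequence), which is methylated in the same flask.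

**Step 7**
Reactants: 14 (4E)-4-methylhept-4-en-2-yne; 10 8-phenylmenthyl (2E,4Z)-5-iodo-2,4-dimethylpenta-2,4-dienoate
Product: 17 8-phenylmenthyl (2E,4Z,6E,8E)-2,4,6,8-tetramethylundeca-2,4,6,8-tetraenoate, via dienylzirconocene chloride 15 (not isolated), via dienylzinc chloride 16 (not isolated)
Conditions: Cp2Zr(H)Cl (1.2 equiv), THF, 50 °C; ZnCl2, THF, 0 °C; then 10, Pd(PPh3)4 (5 mol%), rt, dark
Reagents that add atoms: none
Why: syn-Hydrozirconation with regio-equilibration should place zirconium on the less hindered methyl-bearing alkyne carbon, and zirconium-to-zinc transmetalation and Negishi coupling proceed with retention at both partners, so the (6E) and (4Z) geometries follow from the two fragments.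

**Step 8**
Reactants: 17 8-phenylmenthyl (2E,4Z,6E,8E)-2,4,6,8-tetramethylundeca-2,4,6,8-tetraenoate
Product: 19 8-phenylmenthyl (1S,4S,5R,6S)-1,3,6-trimethyl-4-[(2E)-pent-2-en-2-yl]bicyclo[3.1.0]hex-2-ene-6-carboxylate, via cyclopentenyl cation aluminium enolate 18 (not isolated)
Conditions: Me2AlCl (0.5 equiv), CH2Cl2, −78 to −20 °C
Reagents that add atoms: none
Why: Me2AlCl on the ester carbonyl polarises the triene so that tetraenoate atoms C3–C7 act as a pentadienyl cation, which closes by conrotatory 4π electrocyclisation (C3–C7, the C5–C4 bond of the bicycle, cyclopentene ring), and the aluminium enolate carbon C2 then collapses onto the allyl cation terminus C4 (3-exo-trig, the C6–C1 bond, cyclopropane); this is the known Lewis-acid cycloisomerisation of (E,Z,E)-polyenoate esters to bicyclo[3.1.0]hex-2-enes (formal [π4a+π2a] cycloaddition, vinylogous Nazarov type). The absolute sense is set at the enoate β-carbon (future C5): in the s-trans ester–aluminium complex the phenyl ring of the auxiliary stacks over one π-face, so the triene tail coils onto and bonds from the open face. Conrotation with both terminal substituents outside then places the pentenyl group at C4 trans to the ester-bearing carbon, that is anti to the cyclopropane, and the cyclopropane can only close cis on the face of C5 that carries the enolate carbon, which fixes C1. At C6 the aluminium-bound carboxylate takes the exo position and the methyl the endo one, as also follows from antarafacial addition to the (2E)-enoate. The step needs π-facial selectivity, which the auxiliary is meant to provide (the two possible products are diastereomers and separable), and periselectivity over thermal disrotatory 6π closure to a cyclohexadiene, which the low temperature and the Lewis acid should secure.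

**Step 9**
Reactants: 19 8-phenylmenthyl bicyclic ester
Product: 20 [(1S,4S,5R,6S)-1,3,6-trimethyl-4-[(2E)-pent-2-en-2-yl]bicyclo[3.1.0]hex-2-en-6-yl]methanol
Conditions: LiAlH4, THF, 0 to 40 °C
Reagents that add atoms: none
Why: Hydride reduction of the hindered ester to the primary alcohol releases the auxiliary alcohol 4 for re-use and touches no stereocentre.

**Step 10**
Reactants: 20 bicyclic primary alcohol
Product: 21 (1S,4S,5R,6S)-1,3,6-trimethyl-4-[(2E)-pent-2-en-2-yl]bicyclo[3.1.0]hex-2-ene-6-carbaldehyde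
Conditions: Dess–Martin periodinane, NaHCO3, CH2Cl2, rt
Reagents that add atoms: none
Why: Dess–Martin oxidation gives an aldehyde that has no α-hydrogen and cannot epimerise, and whose formyl group is trans to the ring alkene on the cyclopropane, so no retro-Claisen-type rearrangement is open to it.

**Step 11**
Reactants: 21 bicyclic aldehyde; 22 methyl 2-methyl-3-oxopentanoate
Product: 24 methyl 5-hydroxy-2,4-dimethyl-3-oxo-5-[(1S,4S,5R,6S)-1,3,6-trimethyl-4-[(2E)-pent-2-en-2-yl]bicyclo[3.1.0]hex-2-en-6-yl]pentanoate (diastereomer mixture in the chain), via keto ester dianion 23 (not isolated)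
Conditions: 22, NaH then n-BuLi, THF, 0 °C; then 21, −78 °C; aq NH4Cl
Reagents that add atoms: none
Why: Aldol addition of the γ-carbon of the β-keto ester dianion (Weiler type) to the non-enolisable aldehyde; the three new chain stereocentres form as a mixture and are all removed in steps 12 and 13.

**Step 12**
Reactants: 24 δ-hydroxy-β-keto ester
Product: 25 methyl 2,4-dimethyl-3,5-dioxo-5-[(1S,4S,5R,6S)-1,3,6-trimethyl-4-[(2E)-pent-2-en-2-yl]bicyclo[3.1.0]hex-2-en-6-yl]pentanoate
Conditions: Dess–Martin periodinane, CH2Cl2, rt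
Reagents that add atoms: none
Why: Dess–Martin oxidation of the secondary alcohol gives the 3,5-diketo ester without touching the alkenes.

**Step 13**
Reactants: 25 3,5-diketo ester
Product: 26 4-hydroxy-3,5-dimethyl-6-[(1S,4S,5R,6S)-1,3,6-trimethyl-4-[(2E)-pent-2-en-2-yl]bicyclo[3.1.0]hex-2-en-6-yl]-2H-pyran-2-one
Conditions: DBU, toluene, 60 °C
Reagents that add atoms: none
Why: Base-mediated enolisation and lactonisation of the δ-keto enol oxygen onto the methyl ester (6-exo-trig acyl substitution) should give the 4-hydroxy-2-pyranone.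

**Step 14**
Reactants: 26 4-hydroxy-2-pyranone
Product: 28 2-methoxy-3,5-dimethyl-6-[(1S,4S,5R,6S)-1,3,6-trimethyl-4-[(2E)-pent-2-en-2-yl]bicyclo[3.1.0]hex-2-en-6-yl]-4H-pyran-4-one, via hydroxypyrylium triflate 27 (not isolated)
Conditions: MeOTf, CH2Cl2, rt; then aq NaHCO3
Reagents that add atoms: methyl trifluoromethanesulfonate COS(=O)(=O)C(F)(F)F
Why: A hard methylating agent alkylates the neutral hydroxypyranone at the lactone carbonyl oxygen, and deprotonation of the resulting 2-methoxy-4-hydroxypyrylium ion gives the α-methoxy-γ-pyrone and not the γ-methoxy-α-pyrone.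

**Step 15**
Reactants: 28 pentenyl bicyclic γ-pyrone
Product: 30 2-methoxy-3,5-dimethyl-6-[(1S,4R,5R,6S)-1,3,6-trimethyl-4-(3-oxopent-1-en-2-yl)bicyclo[3.1.0]hex-2-en-6-yl]-4H-pyran-4-one (target), via allylic hydroperoxide 29 (not isolated)
Conditions: O2, tetraphenylporphyrin (cat.), visible light, CH2Cl2, 0 °C; then Ac2O, pyridine, DMAP (cat.), 0 °C to rt
Reagents that add atoms: dioxygen O=O
Why: Schenck ene reaction of singlet oxygen at the more exposed side-chain alkene, with hydrogen abstraction from the methyl that is geminal to the bulky ring and cis to the ethyl group (cis effect and large-group effect), should give the secondary allylic hydroperoxide, which acetylation and base-induced O–O cleavage (Kornblum–DeLaMare-type dehydration) convert into the enone; the carbinol centre of 29 forms as a mixture and is destroyed, and the ring alkene is screened by the C1 methyl and C4 substituent on one face and the endo C6 methyl on the other.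

**Compound list**

1 | prop-2-yn-1-ol | C#CCO | starting material
2 | bromomagnesium (2Z)-3-(bromomagnesio)-2-methylprop-2-en-1-olate (formed in the flask) | Br[Mg]/C=C(/C)CO[Mg]Br | intermediate
3 | (2Z)-3-iodo-2-methylprop-2-en-1-ol | OC/C(C)=C\I | intermediate
4 | (−)-8-phenylmenthol, (1R,2S,5R)-5-methyl-2-(2-phenylpropan-2-yl)cyclohexan-1-ol | O[C@@H]1C[C@H](C)CC[C@H]1C(C)(C)c1ccccc1 | starting material
5 | 2-bromopropanoyl bromide (racemic) | CC(Br)C(Br)=O | starting material
6 | 8-phenylmenthyl 2-bromopropanoate (both epimers at the bromide carbon) | CC(Br)C(=O)O[C@@H]1C[C@H](C)CC[C@H]1C(C)(C)c1ccccc1 | intermediate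
7 | [1-(8-phenylmenthyloxy)-1-oxopropan-2-yl]triphenylphosphonium bromide (formed in the flask) | CC(C(=O)O[C@@H]1C[C@H](C)CC[C@H]1C(C)(C)c1ccccc1)[P+](c1ccccc1)(c1ccccc1)c1ccccc1.[Br-] | intermediate
8 | 8-phenylmenthyl 2-(triphenyl-λ5-phosphanylidene)propanoate | CC(=P(c1ccccc1)(c1ccccc1)c1ccccc1)C(=O)O[C@@H]1C[C@H](C)CC[C@H]1C(C)(C)c1ccccc1 | intermediate
9 | (2Z)-3-iodo-2-methylprop-2-enal (formed in the flask) | O=C/C(C)=C\I | intermediate
10 | 8-phenylmenthyl (2E,4Z)-5-iodo-2,4-dimethylpenta-2,4-dienoate | I/C=C(C)\C=C(/C)C(=O)O[C@@H]1C[C@H](C)CC[C@H]1C(C)(C)c1ccccc1 | intermediate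
11 | (2E)-2-methylpent-2-enal | CC/C=C(\C)C=O | starting material
12 | (3E)-1,1-dibromo-3-methylhexa-1,3-diene | CC/C=C(\C)C=C(Br)Br | intermediate
13 | lithium (3E)-3-methylhex-3-en-1-yn-1-ide (formed in the flask) | CC/C=C(\C)C#C[Li] | intermediate
14 | (4E)-4-methylhept-4-en-2-yne | CC/C=C(\C)C#CC | intermediate
15 | chlorobis(cyclopentadienyl)[(2E,4E)-4-methylhepta-2,4-dien-2-yl]zirconium (formed in the flask; cyclopentadienyl rings drawn σ-bonded) | CC/C=C(C)/C=C(\C)[Zr](Cl)(C1C=CC=C1)C1C=CC=C1 | intermediate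
16 | chloro[(2E,4E)-4-methylhepta-2,4-dien-2-yl]zinc (formed in the flask) | CC/C=C(C)/C=C(\C)[Zn]Cl | intermediate
17 | 8-phenylmenthyl (2E,4Z,6E,8E)-2,4,6,8-tetramethylundeca-2,4,6,8-tetraenoate | CC/C=C(C)/C=C(C)/C=C(C)\C=C(/C)C(=O)O[C@@H]1C[C@H](C)CC[C@H]1C(C)(C)c1ccccc1 | intermediate
18 | trans-4,5-disubstituted 1,3-dimethylcyclopentenyl cation carrying the chlorodimethylaluminate ester enolate (formed in the flask) | CC/C=C(\C)[C@H]1C(C)=C[C+](C)[C@@H]1C(C)=C(O[Al-](C)(C)Cl)O[C@@H]1C[C@H](C)CC[C@H]1C(C)(C)c1ccccc1 | intermediate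
19 | 8-phenylmenthyl (1S,4S,5R,6S)-1,3,6-trimethyl-4-[(2E)-pent-2-en-2-yl]bicyclo[3.1.0]hex-2-ene-6-carboxylate | CC/C=C(\C)[C@H]1C(C)=C[C@@]2(C)[C@@H]1[C@]2(C)C(=O)O[C@@H]1C[C@H](C)CC[C@H]1C(C)(C)c1ccccc1 | intermediate
20 | [(1S,4S,5R,6S)-1,3,6-trimethyl-4-[(2E)-pent-2-en-2-yl]bicyclo[3.1.0]hex-2-en-6-yl]methanol | CC/C=C(\C)[C@H]1C(C)=C[C@@]2(C)[C@@H]1[C@]2(C)CO | intermediate
21 | (1S,4S,5R,6S)-1,3,6-trimethyl-4-[(2E)-pent-2-en-2-yl]bicyclo[3.1.0]hex-2-ene-6-carbaldehyde | CC/C=C(\C)[C@H]1C(C)=C[C@@]2(C)[C@@H]1[C@]2(C)C=O | intermediate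
22 | methyl 2-methyl-3-oxopentanoate | CCC(=O)C(C)C(=O)OC | starting material
23 | sodium lithium dianion of methyl 2-methyl-3-oxopentanoate (formed in the flask) | C[CH-]C(=O)C(C)=C([O-])OC.[Na+].[Li+] | intermediate
24 | methyl 5-hydroxy-2,4-dimethyl-3-oxo-5-(bicyclyl)pentanoate, bicyclyl as in 20 (chain diastereomers) | CC/C=C(\C)[C@H]1C(C)=C[C@@]2(C)[C@@H]1[C@]2(C)C(O)C(C)C(=O)C(C)C(=O)OC | intermediate
25 | methyl 2,4-dimethyl-3,5-dioxo-5-(bicyclyl)pentanoate | CC/C=C(\C)[C@H]1C(C)=C[C@@]2(C)[C@@H]1[C@]2(C)C(=O)C(C)C(=O)C(C)C(=O)OC | intermediate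
26 | 4-hydroxy-3,5-dimethyl-6-[(1S,4S,5R,6S)-1,3,6-trimethyl-4-[(2E)-pent-2-en-2-yl]bicyclo[3.1.0]hex-2-en-6-yl]-2H-pyran-2-one | CC/C=C(\C)[C@H]1C(C)=C[C@@]2(C)[C@@H]1[C@]2(C)c1oc(=O)c(C)c(O)c1C | intermediate
27 | 4-hydroxy-2-methoxy-3,5-dimethyl-6-(bicyclyl)pyrylium trifluoromethanesulfonate (formed in the flask) | CC/C=C(\C)[C@H]1C(C)=C[C@@]2(C)[C@@H]1[C@]2(C)c1[o+]c(OC)c(C)c(O)c1C.[O-]S(=O)(=O)C(F)(F)F | intermediate
28 | 2-methoxy-3,5-dimethyl-6-[(1S,4S,5R,6S)-1,3,6-trimethyl-4-[(2E)-pent-2-en-2-yl]bicyclo[3.1.0]hex-2-en-6-yl]-4H-pyran-4-one | CC/C=C(\C)[C@H]1C(C)=C[C@@]2(C)[C@@H]1[C@]2(C)c1oc(OC)c(C)c(=O)c1C | intermediate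
29 | 6-[(1S,4R,5R,6S)-4-(3-hydroperoxypent-1-en-2-yl)-1,3,6-trimethylbicyclo[3.1.0]hex-2-en-6-yl]-2-methoxy-3,5-dimethyl-4H-pyran-4-one (carbinol epimers; formed in the flask) | C=C(C(CC)OO)[C@H]1C(C)=C[C@@]2(C)[C@@H]1[C@]2(C)c1oc(OC)c(C)c(=O)c1C | intermediate
30 | 2-methoxy-3,5-dimethyl-6-[(1S,4R,5R,6S)-1,3,6-trimethyl-4-(3-oxopent-1-en-2-yl)bicyclo[3.1.0]hex-2-en-6-yl]-4H-pyran-4-one | C=C(C(=O)CC)[C@H]1C(C)=C[C@@]2(C)[C@@H]1[C@]2(C)c1oc(OC)c(C)c(=O)c1C | target

**Step count.** Total: 15 steps. Longest linear sequence: 12 steps (4 → 6 → 8 → 10 → 17 → 19 → 20 → 21 → 24 → 25 → 26 → 28 → 30).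

**Steps most likely to fail**

1. Step 8. The auxiliary may discriminate the two π-faces only weakly, or in the opposite sense if the enoate reacts through the s-cis aluminium complex. The bulky ester may also slow the Lewis-acid pathway enough for thermal 6π electrocyclisation or double-bond isomerisation to compete. The fallback replaces auxiliary control by resolution; it sets out from 3 and 14 and comes back at 20. Tandem MnO2 oxidation and Wittig olefination of 3 with commercial ethyl 2-(triphenyl-λ5-phosphanylidene)propanoate should give ethyl (2E,4Z)-5-iodo-2,4-dimethylpenta-2,4-dienoate F1. Negishi coupling with 16 (made from 14 as in step 7) should give ethyl (2E,4Z,6E,8E)-2,4,6,8-tetramethylundeca-2,4,6,8-tetraenoate F2. Its Me2AlCl cycloisomerisation is the known reaction without modification and should give the racemic bicyclic ethyl ester F3, and LiAlH4 then the racemic alcohol F4. Acylation with (1S)-camphanic chloride (pyridine, DMAP) should give two diastereomeric camphanates, separable by crystallisation or chromatography; the (1S,4S,5R,6S)-configured camphanate F5 (assigned by X-ray analysis) is kept and the diastereomeric camphanate F6 is set aside. Methanolysis of F5 (K2CO3, MeOH) returns 20.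

2. Step 15. Singlet oxygen may abstract hydrogen from the ethyl CH2 or from ring C4–H, or attack the ring alkene, and the new exocyclic double bond may drift into conjugation with the ring during the basic dehydration. The fallback fixes the position of the oxygen by dihydroxylation; it sets out from 28 and comes back at 30. OsO4 (cat.) with N-methylmorpholine N-oxide in acetone/water should dihydroxylate the side-chain alkene to the 2,3-dihydroxypentan-2-yl compound F7 (carbinol diastereomers, both usable). SO3·pyridine, DMSO and iPr2NEt should oxidise the secondary alcohol to the 2-hydroxy-3-oxopentan-2-yl compound F8. Burgess reagent (toluene, 50 °C) should then dehydrate the tertiary alcohol by syn-elimination towards the methyl group to give 30.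

3. Step 7. Hydrozirconation may place zirconium partly on the alkyne carbon next to the alkene, and the (4Z) geometry may erode, or the tetraene may electrocyclise, during the coupling. The fallback fixes the regiochemistry by two successive couplings on the dibromide; it sets out from 10 and 12 and comes back at 17. Miyaura borylation of 10 (bis(pinacolato)diboron, PdCl2(PPh3)2, PPh3, KOPh, toluene, 50 °C) should give the 8-phenylmenthyl (2E,4Z)-dienyl pinacol boronate F9 with retention. Suzuki coupling of F9 with 12 (Pd2(dba)3, tri(2-furyl)phosphine, Cs2CO3, THF/H2O, rt) should take place selectively at the bromide trans to the alkenyl group and give the 8-phenylmenthyl (2E,4Z,6Z,8E)-6-bromo-2,4,8-trimethylundeca-2,4,6,8-tetraenoate F10. Negishi methylation (MeZnCl, Pd(t-Bu3P)2, THF, rt) with retention then gives 17.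

**Further compounds**

F1 | step 8 | ethyl (2E,4Z)-5-iodo-2,4-dimethylpenta-2,4-dienoate | I/C=C(C)\C=C(/C)C(=O)OCC
F2 | step 8 | ethyl (2E,4Z,6E,8E)-2,4,6,8-tetramethylundeca-2,4,6,8-tetraenoate | CC/C=C(C)/C=C(C)/C=C(C)\C=C(/C)C(=O)OCC
F3 | step 8 | racemic ethyl (1S,4S,5R,6S)-1,3,6-trimethyl-4-[(2E)-pent-2-en-2-yl]bicyclo[3.1.0]hex-2-ene-6-carboxylate (one enantiomer drawn) | CC/C=C(\C)[C@H]1C(C)=C[C@@]2(C)[C@@H]1[C@]2(C)C(=O)OCC
F4 | step 8 | racemic [(1S,4S,5R,6S)-1,3,6-trimethyl-4-[(2E)-pent-2-en-2-yl]bicyclo[3.1.0]hex-2-en-6-yl]methanol (one enantiomer drawn) | CC/C=C(\C)[C@H]1C(C)=C[C@@]2(C)[C@@H]1[C@]2(C)CO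
F5 | step 8 | [(1S,4S,5R,6S)-1,3,6-trimethyl-4-[(2E)-pent-2-en-2-yl]bicyclo[3.1.0]hex-2-en-6-yl]methyl (1S,4R)-camphanate | CC/C=C(\C)[C@H]1C(C)=C[C@@]2(C)[C@@H]1[C@]2(C)COC(=O)[C@@]12CC[C@@](C)(C(=O)O1)C2(C)C
F6 | step 8 | [(1R,4R,5S,6R)-1,3,6-trimethyl-4-[(2E)-pent-2-en-2-yl]bicyclo[3.1.0]hex-2-en-6-yl]methyl (1S,4R)-camphanate | CC/C=C(\C)[C@@H]1C(C)=C[C@]2(C)[C@H]1[C@@]2(C)COC(=O)[C@@]12CC[C@@](C)(C(=O)O1)C2(C)C
F7 | step 15 | 6-[(1S,4R,5R,6S)-4-(2,3-dihydroxypentan-2-yl)-1,3,6-trimethylbicyclo[3.1.0]hex-2-en-6-yl]-2-methoxy-3,5-dimethyl-4H-pyran-4-one (carbinol diastereomers) | CCC(O)C(C)(O)[C@H]1C(C)=C[C@@]2(C)[C@@H]1[C@]2(C)c1oc(OC)c(C)c(=O)c1C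
F8 | step 15 | 6-[(1S,4R,5R,6S)-4-(2-hydroxy-3-oxopentan-2-yl)-1,3,6-trimethylbicyclo[3.1.0]hex-2-en-6-yl]-2-methoxy-3,5-dimethyl-4H-pyran-4-one (carbinol epimers) | CCC(=O)C(C)(O)[C@H]1C(C)=C[C@@]2(C)[C@@H]1[C@]2(C)c1oc(OC)c(C)c(=O)c1C
F9 | step 7 | 8-phenylmenthyl (2E,4Z)-2,4-dimethyl-5-(4,4,5,5-tetramethyl-1,3,2-dioxaborolan-2-yl)penta-2,4-dienoate | CC1(C)OB(OC1(C)C)/C=C(C)\C=C(/C)C(=O)O[C@@H]1C[C@H](C)CC[C@H]1C(C)(C)c1ccccc1
F10 | step 7 | 8-phenylmenthyl (2E,4Z,6Z,8E)-6-bromo-2,4,8-trimethylundeca-2,4,6,8-tetraenoate | CC/C=C(C)/C=C(Br)/C=C(C)\C=C(/C)C(=O)O[C@@H]1C[C@H](C)CC[C@H]1C(C)(C)c1ccccc1
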